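The trimer is cut at the bond between C4 of the upper flavan unit and C8 of an epiafzelechin-(4β→8)-epiafzelechin dimer, and ring C of that upper unit (O1, C2, C3, C4, C4a, C8a) is made at the flavone level. The key step is a three-component carbonylative annulation of an ortho-iodophenol, carbon monoxide and an arylacetylene, which forms C4–C4a, C3–C4 and O1–C2 in one operation. It exploits the ortho relation of O1 and C4a on ring A and the fact that C4, the later cationic coupling site, can come from CO. Asymmetric hydrogenation then sets C2, and a Friedel–Crafts union with the dimer sets C4 trans.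

Key step: step 5

Assumption: (−)-epiafzelechin 1 is bought as the enantiopure natural product, and its 2R,3R centres are carried unchanged into the two lower units. Flavonoid numbering is used throughout (ring A benzo, ring C pyran, ring B the 2-aryl group).

Step 1
Reactants: 1 (−)-epiafzelechin
Product: 2 5,7,4'-tri-O-benzylepiafzelechin
Conditions: BnBr (3.3 equiv), K2CO3 (3.5 equiv), DMF, 0 °C to rt, argon
Reagents that add atoms: benzyl bromide, BrCc1ccccc1
Why: Williamson etherification in which K2CO3 deprotonates only the three phenols, so the C3 carbinol should stay free and C2 and C3 are untouched.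

Step 2
Reactants: 2 5,7,4'-tri-O-benzylepiafzelechin
Product: 3 4β-(2-ethoxyethoxy)-5,7,4'-tri-O-benzylepiafzelechin
Conditions: DDQ (2 equiv), 2-ethoxyethanol (5 equiv), CH2Cl2, rt
Reagents that add atoms: 2-ethoxyethanol, CCOCCO
Why: DDQ benzylic oxidation in which hydride abstraction from C4, assisted by the 5,7-dioxygenated ring A, gives a C4 carbocation that the alcohol should capture on the β face, opposite the 3-hydroxyl and the 2-aryl group, which sets C4 as the 3,4-trans ether.

Step 3
Reactants: 3 4β-(2-ethoxyethoxy)-5,7,4'-tri-O-benzylepiafzelechin; 2 5,7,4'-tri-O-benzylepiafzelechin (4 equiv, the excess is recovered)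
Product: 4 hexa-O-benzyl epiafzelechin-(4β→8)-epiafzelechin
Conditions: TMSOTf (0.5 equiv), CH2Cl2, −78 °C, then Et3N
Reagents that add atoms: none
Why: Friedel–Crafts alkylation in which TMSOTf ionises the C4 ether and C8 of 2, the most nucleophilic and least hindered ring A position, should attack the carbocation anti to the 3-hydroxyl, which sets C4 of the upper unit 3,4-trans (4β→8), while the excess of 2 outcompetes further chain growth.

Step 4
Reactants: 5 3-(benzyloxy)phenol
Product: 6 5-(benzyloxy)-2-iodophenol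
Conditions: I2 (1.05 equiv), NaHCO3 (1.1 equiv), THF/H2O (1:1), 0 °C to rt
Reagents that add atoms: iodine, II
Why: Electrophilic aromatic iodination of the phenoxide, which should occur at C6 of 5 (ortho to the phenoxide oxygen, para to the benzyloxy group, less hindered than C2); any 4-iodo isomer would be removed by chromatography.

Step 5
Reactants: 6 5-(benzyloxy)-2-iodophenol; 7 1-(benzyloxy)-4-ethynylbenzene (1.2 equiv)
Product: 10 7-(benzyloxy)-2-[4-(benzyloxy)phenyl]-4H-chromen-4-one, via ortho-hydroxyaryl ynone 8 (not isolated), via diethylamino enone 9 (not isolated)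
Conditions: CO (20 bar), PdCl2(dppf) (3 mol %), Et2NH, 120 °C
Reagents that add atoms: carbon monoxide, [C-]#[O+]
Why: Oxidative addition of the C–I bond of 6 to zerovalent palladium and insertion of CO give an aroylpalladium species, which forges C4–C4a, and its coupling with alkyne 7 gives ynone 8; Et2NH then adds to the triple bond to give enaminone 9, and the ortho hydroxyl displaces the amine at C2 by addition–elimination, which forges O1–C2. The closest known reaction type is the carbonylative Sonogashira coupling–cyclisation of ortho-iodophenols with terminal alkynes to flavones. Ring C closes in the 6-endo mode (6-endo-trig on 9, formally 6-endo-dig on 8). No stereocenter is formed, because C2 and C4 are made at the sp2 level on purpose and are set in steps 6 and 7. The step needs carbonylative over direct alkynylation (which would lead to a 2-arylbenzofuran) and 6-endo over 5-exo closure (which would lead to an aurone); CO pressure on the electron-rich arylpalladium should secure the first and the amine-adduct pathway the second, while the ortho relation of iodine and hydroxyl in 6 fixes that the carbonyl carbon bonds to C4a and the oxygen to C2.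

Step 6
Reactants: 10 7-(benzyloxy)-2-[4-(benzyloxy)phenyl]-4H-chromen-4-one
Product: 12 (2S,4S)-7-(benzyloxy)-2-[4-(benzyloxy)phenyl]chroman-4-ol, via (2S)-flavanone 11 (not isolated)
Conditions: H2 (120 bar), [Ru(cod)(2-methylallyl)2] (5 mol %), 1,3-bis[(R)-1-(1-naphthyl)ethyl]imidazolinium tetrafluoroborate (10 mol %; the S,S salt is taken if the first run shows the 2R series), KOtBu (15 mol %), toluene, 40 °C
Reagents that add atoms: none
Why: Asymmetric hydrogenation of a flavone with a ruthenium N-heterocyclic carbene catalyst, in which the chiral carbene ligand should direct hydrogen to one face of C2=C3 and set C2 as S (flavanone 11) before the ketone is reduced cis to the aryl group; the C4 configuration is of no consequence because C4 is ionised in step 7, and the benzyl ethers are inert to this palladium-free catalyst.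

Step 7
Reactants: 12 (2S,4S)-7-(benzyloxy)-2-[4-(benzyloxy)phenyl]chroman-4-ol; 4 hexa-O-benzyl epiafzelechin-(4β→8)-epiafzelechin (1.5 equiv)
Product: 13 octa-O-benzyl (2S)-7,4'-dihydroxyflavan-(4β→8)-epiafzelechin-(4β→8)-epiafzelechin
Conditions: TMSOTf (0.5 equiv), 4 Å molecular sieves, CH2Cl2, −78 to −40 °C, then Et3N
Reagents that add atoms: none
Why: Friedel–Crafts alkylation in which TMSOTf ionises the benzylic alcohol to the flavan-4-yl carbocation, stabilised by the para 7-benzyloxy group; C8 of the upper unit of 4, the only open ring A position next to the pyran oxygen, should attack along the axial trajectory on the face opposite the equatorial 2-aryl group, which sets C4 as R (2,4-trans), and the low temperature should keep the existing interflavan bond intact.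

Step 8
Reactants: 13 octa-O-benzyl (2S)-7,4'-dihydroxyflavan-(4β→8)-epiafzelechin-(4β→8)-epiafzelechin
Product: 14 (2S)-7,4'-dihydroxyflavan-(4β→8)-epiafzelechin-(4β→8)-epiafzelechin
Conditions: H2 (1 atm), Pd(OH)2/C, THF/MeOH/H2O, rt
Reagents that add atoms: none
Why: Hydrogenolysis of the eight benzyl ethers, in which the cyclic O1–C2 ethers and the interflavan bonds should survive the neutral conditions, as is usual for benzylated proanthocyanidins, and no stereocenter is touched.

Compound list
1 | (−)-epiafzelechin, (2R,3R)-2-(4-hydroxyphenyl)chroman-3,5,7-triol | Oc1cc(O)c2c(c1)O[C@H](c1ccc(O)cc1)[C@H](O)C2 | starting material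
2 | 5,7,4'-tri-O-benzylepiafzelechin, (2R,3R)-5,7-bis(benzyloxy)-2-[4-(benzyloxy)phenyl]chroman-3-ol | c1ccc(COc2cc(OCc3ccccc3)c3c(c2)O[C@H](c2ccc(OCc4ccccc4)cc2)[C@H](O)C3)cc1 | intermediate
3 | 4β-(2-ethoxyethoxy)-5,7,4'-tri-O-benzylepiafzelechin (2,3-cis-3,4-trans) | c1ccc(COc2cc(OCc3ccccc3)c3c(c2)O[C@H](c2ccc(OCc4ccccc4)cc2)[C@H](O)[C@H]3OCCOCC)cc1 | intermediate
4 | hexa-O-benzyl epiafzelechin-(4β→8)-epiafzelechin (5,7,4'-tri-O-benzyl on each unit, both 3-hydroxyls free) | c1c(OCc3ccccc3)cc(OCc3ccccc3)c2c1O[C@H](c1ccc(OCc3ccccc3)cc1)[C@H](O)[C@H]2c1c(OCc3ccccc3)cc(OCc3ccccc3)c2c1O[C@H](c1ccc(OCc3ccccc3)cc1)[C@H](O)C2 | intermediate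
5 | 3-(benzyloxy)phenol | Oc1cccc(OCc2ccccc2)c1 | starting material
6 | 5-(benzyloxy)-2-iodophenol | Oc1cc(OCc2ccccc2)ccc1I | intermediate
7 | 1-(benzyloxy)-4-ethynylbenzene | C#Cc1ccc(OCc2ccccc2)cc1 | starting material
8 | 1-[4-(benzyloxy)-2-hydroxyphenyl]-3-[4-(benzyloxy)phenyl]prop-2-yn-1-one | O=C(C#Cc1ccc(OCc2ccccc2)cc1)c1ccc(OCc2ccccc2)cc1O | intermediate (not isolated)
9 | (E)-1-[4-(benzyloxy)-2-hydroxyphenyl]-3-[4-(benzyloxy)phenyl]-3-(diethylamino)prop-2-en-1-one | CCN(CC)/C(c1ccc(OCc2ccccc2)cc1)=C/C(=O)c1ccc(OCc2ccccc2)cc1O | intermediate (not isolated)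
10 | 7-(benzyloxy)-2-[4-(benzyloxy)phenyl]-4H-chromen-4-one | O=c1cc(-c2ccc(OCc3ccccc3)cc2)oc2cc(OCc3ccccc3)ccc12 | intermediate
11 | (2S)-7-(benzyloxy)-2-[4-(benzyloxy)phenyl]chroman-4-one | O=C1C[C@@H](c2ccc(OCc3ccccc3)cc2)Oc2cc(OCc3ccccc3)ccc12 | intermediate (not isolated)
12 | (2S,4S)-7-(benzyloxy)-2-[4-(benzyloxy)phenyl]chroman-4-ol (2,4-cis) | c1ccc(COc2ccc([C@@H]3C[C@H](O)c4ccc(OCc5ccccc5)cc4O3)cc2)cc1 | intermediate
13 | octa-O-benzyl (2S)-7,4'-dihydroxyflavan-(4β→8)-epiafzelechin-(4β→8)-epiafzelechin (all phenols benzylated, both 3-hydroxyls free) | c1ccccc1COc1ccc([C@@H]2C[C@@H](c3c(OCc5ccccc5)cc(OCc5ccccc5)c4c3O[C@H](c3ccc(OCc5ccccc5)cc3)[C@H](O)[C@H]4c3c(OCc5ccccc5)cc(OCc5ccccc5)c4c3O[C@H](c3ccc(OCc5ccccc5)cc3)[C@H](O)C4)c3ccc(OCc5ccccc5)cc3O2)cc1 | intermediate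
14 | (2S)-7,4'-dihydroxyflavan-(4β→8)-epiafzelechin-(4β→8)-epiafzelechin (upper unit 2S,4R, 2,4-trans) | Oc1ccc([C@@H]2C[C@@H](c3c(O)cc(O)c4c3O[C@H](c3ccc(O)cc3)[C@H](O)[C@H]4c3c(O)cc(O)c4c3O[C@H](c3ccc(O)cc3)[C@H](O)C4)c3ccc(O)cc3O2)cc1 | target

Total step count: 8. Longest linear sequence: 5 steps (1, 2, 3, 7, 8; the branch 4, 5, 6, 7, 8 is equally long).

Steps most likely to fail

Step 7. The flavanyl cation may attack a C6 position of 4 instead of C8, the acid may cleave and scramble the interflavan bond already present, or the trans facial selectivity may erode. The fallback changes the order of union. It sets out from 12 and 2: under the same TMSOTf conditions 12 is coupled with monomer 2 (3 equiv), which reacts only at C8, to give (2S)-7,4'-bis(benzyloxy)flavan-(4β→8)-5,7,4'-tri-O-benzylepiafzelechin F1. DDQ and 2-ethoxyethanol then oxidise C4 of its epiafzelechin unit to the 4β-(2-ethoxyethoxy) ether F2, whose C8 is now blocked so that it cannot self-condense. TMSOTf-mediated coupling of F2 with 2 comes back to the route at 13.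

Step 6. The hydrogenation may stall at the ketone, reduce an arene ring or discriminate the two faces of C2=C3 poorly. The fallback sets C2 by resolution and sets out from 10. An achiral copper hydride (Cu(OAc)2, 1,2-bis(diphenylphosphino)benzene, PhSiH3, t-BuOH, toluene, rt) reduces only C2=C3 to give racemic 7-(benzyloxy)-2-[4-(benzyloxy)phenyl]chroman-4-one F3. Asymmetric transfer hydrogenation with RuCl[(S,S)-TsDPEN](p-cymene) in HCO2H/Et3N then acts as a kinetic resolution: the 2S enantiomer is reduced to the cis alcohol, which comes back to the route at 12. The unreacted (2R)-7-(benzyloxy)-2-[4-(benzyloxy)phenyl]chroman-4-one F4 is racemised with DBU through reversible ring opening and recycled.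

Step 3. Chain growth may continue, because electrophile 3 and product 4 both carry a free C8, and removal of the large excess of 2 may be tedious. The fallback blocks C8 of the electrophile and sets out from 2. NBS in CH2Cl2 at −20 °C gives 8-bromo-5,7,4'-tri-O-benzylepiafzelechin F5. DDQ and 2-ethoxyethanol convert it into 8-bromo-4β-(2-ethoxyethoxy)-5,7,4'-tri-O-benzylepiafzelechin F6. TMSOTf-mediated coupling with 2 (1.2 equiv) gives the 8-bromo hexa-O-benzyl epiafzelechin-(4β→8)-epiafzelechin F7. Bromine–lithium exchange (n-BuLi, 3.5 equiv, THF, −78 °C, then MeOH) removes the blocking group and comes back to the route at 4.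

Further compounds
F1 | step 7 | (2S)-7,4'-bis(benzyloxy)flavan-(4β→8)-5,7,4'-tri-O-benzylepiafzelechin | c1ccccc1COc1ccc([C@@H]2C[C@@H](c3c(OCc5ccccc5)cc(OCc5ccccc5)c4c3O[C@H](c3ccc(OCc5ccccc5)cc3)[C@H](O)C4)c3ccc(OCc5ccccc5)cc3O2)cc1
F2 | step 7 | (2S)-7,4'-bis(benzyloxy)flavan-(4β→8)-4β-(2-ethoxyethoxy)-5,7,4'-tri-O-benzylepiafzelechin | c1ccccc1COc1ccc([C@@H]2C[C@@H](c3c(OCc5ccccc5)cc(OCc5ccccc5)c4c3O[C@H](c3ccc(OCc5ccccc5)cc3)[C@H](O)[C@H]4OCCOCC)c3ccc(OCc5ccccc5)cc3O2)cc1
F3 | step 6 | racemic 7-(benzyloxy)-2-[4-(benzyloxy)phenyl]chroman-4-one | O=C1CC(c2ccc(OCc3ccccc3)cc2)Oc2cc(OCc3ccccc3)ccc12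
F4 | step 6 | (2R)-7-(benzyloxy)-2-[4-(benzyloxy)phenyl]chroman-4-one | O=C1C[C@H](c2ccc(OCc3ccccc3)cc2)Oc2cc(OCc3ccccc3)ccc12
F5 | step 3 | 8-bromo-5,7,4'-tri-O-benzylepiafzelechin | c1ccc(COc2cc(OCc3ccccc3)c3c(c2Br)O[C@H](c2ccc(OCc4ccccc4)cc2)[C@H](O)C3)cc1
F6 | step 3 | 8-bromo-4β-(2-ethoxyethoxy)-5,7,4'-tri-O-benzylepiafzelechin | c1ccc(COc2cc(OCc3ccccc3)c3c(c2Br)O[C@H](c2ccc(OCc4ccccc4)cc2)[C@H](O)[C@H]3OCCOCC)cc1
F7 | step 3 | 8-bromo hexa-O-benzyl epiafzelechin-(4β→8)-epiafzelechin (bromine on C8 of the upper unit) | Brc1c(OCc3ccccc3)cc(OCc3ccccc3)c2c1O[C@H](c1ccc(OCc3ccccc3)cc1)[C@H](O)[C@H]2c1c(OCc3ccccc3)cc(OCc3ccccc3)c2c1O[C@H](c1ccc(OCc3ccccc3)cc1)[C@H](O)C2
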